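Four questions stand on this flask, and each turns on how much substrate is in solution.

    solid substrate ⇌ dissolved substrate, rate k1*(cs1 - [dissolved substrate]) while solid is left; crystals form when [dissolved substrate] > cs1 (cs1 = 0.48 M, k1 = 0.016 h⁻¹)
    dissolved substrate + reagent → target (k2 = 0.066 L mol⁻¹ h⁻¹)
    dissolved substrate + target → side product (k3 = 0.068 L mol⁻¹ h⁻¹)
    2 solid substrate → homo dimer (k4 = 0.034 L mol⁻¹ h⁻¹)

solid substrate 0.80 M; reagent 0.880 M; time 4.0 d

- percentages count the solid substrate that a species holds: one side product or homo dimer counts as two
- two of one species on the left: rate k times its square, two consumed each time
- solid, in amounts per volume of the solution: solid substrate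
- at the start none of the solid substrate is in solution
- dissolved substrate means what is dissolved; the solid is not counted in it
- run time (flask): 4.0 d

- Saturday's: doubling the solubility in step 1, all else as stated
- Sunday's: doubling the amount of reagent, all else as stated
- Friday's: doubling the dissolution coefficient of step 1, all else as stated

- target at 4.0 d, in percent of the solid substrate charged
- concentration of dissolved substrate in solution at 25 h, in percent of saturation
- the change that raises the amount of target at 4.0 d, in percent of the solid substrate charged most ("none" if none brings more than 2 percentage points) (Saturday's / Sunday's / Friday's / none)
- amount of target at 4.0 d, in percent of the solid substrate charged, after Sunday's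

**What matters.** While solid stands, dissolved substrate gains by dissolution and loses to reagent. With reagent frozen at its charge, that loss is pseudo-first-order, and the level relaxes to a plateau where gain and loss balance. Each per cent of error in the dissolution coefficient, or in the step 2 constant, moves this plateau by 0.784 per cent. Solubility cancels from the asked percentage of saturation. The dimerisation constant enters this level through whether solid stands at 25 h. The side-step constant matters through target.

**The numbers.** Dimerisation without dissolution leaves 42.4% of the charge as solid at 25 h, and dissolution at full drive takes less, 24.0%, so solid stands. The loss constant is 0.0581 h⁻¹, and with the dissolution coefficient the relaxation constant is 0.0741 h⁻¹. This gives 13.0%: the plateau, the fraction of the charge in solution where gain and loss balance. Saturation equals 60.0% of the charge, so the relaxing level at 25 h is 18.2% of saturation. By then about 10.3% of the charge is target, which costs 9.32% of the reagent. The side drain, 0.00558 h⁻¹, is smaller than the main loss. This reckoning stops here, with no figure of its own for target at 4.0 d.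

**Result.** The forecast, treating “the dimer and dissolution as competing sinks”, gave 30.3%, 18.2%, Sunday's and 38.3%. The flask gives 30.2% and 18.2%. Sunday's change gains most, 8.2 percentage points against 4.5 points and 3.9 points, and reaches 38.4%.

**Plateau again.** The flask's 18.2% at 25 h lies close to the reckoned 18.2%. The neighbour flask read at 40 h, with solid substrate still at 15.0%, holds 12.3% of the charge dissolved, close to the 12.3% that the plateau gives. In the flask, the side step and the low solubility are two parts of what holds target down: against 30.2% at 4.0 d, target reaches 43.0% with the side step taken away and 39.9% with the solubility limit taken away.

Its constants are assumed; the result is computed.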